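## Structural features

The target is a germacranolide: a ten-membered carbocycle C1–C10 with a Z trisubstituted olefin C4=C5 (methyl C15), a trans (1β,10α) epoxide on C1/C10 (methyl C14) and a trans-fused α-methylene-γ-butyrolactone running from C7 through C11/C12 to O6. O3 carries a benzoate and O8 a (2R,3S)-2,3-dimethyloxirane-2-carboxylate; its ring methyls are cis, so it is the epoxide of tiglic acid, not of angelic acid. Six stereocentres lie on the ring: C6, C7 and C8 are contiguous, C1 and C10 are contiguous, and C3 stands alone between C2 and the olefin; two more sit in the side-chain epoxide. Fragile groups are the α-methylene lactone (Michael acceptor, reduced by borohydride), the 1,10-epoxide (transannular opening onto C4=C5 under acid), the allylic benzoate, the glycidic ester, and the 8β-hydroxyl/12,6-lactone pair, which can translactonise under base. The real difficulty is the medium ring together with the relative configuration between three separated groups of stereocentres (C6/C7, C1/C10, and the remote carbinols C3 and C8). The key step uses the fact that C3 and C8 both bear oxygen and face each other 1,6 across the ring: a temporary C3–C8 bond turns the ring into a cis-decalin whose ring A (C3–C8, C15 on C4, side chain on C7) is carvone and whose ring B (C3, C2, C1, C10, C9, C8) is a cyclohexene. In that decalin C4=C5 is necessarily cis, C1/C10 can be oxygenated on a rigid bicycle, and glycol scission of the ring-fusion diol returns both oxygens as ketones. After scission O10 lies β to the C8 ketone, which is used to control C8.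

## Logic of the disconnections

**34 to 32 (C11=C13 to C11–H/C13–H3, no skeletal bond).** The exocyclic olefin is removed first because it would not survive hydride reagents, fluoride or alkoxides. The gain is a robust α-methyl lactone through the whole route. The demand is a last step that dehydrogenates only toward C13 in the presence of two esters and two epoxides; this is done through selenide 33.

**32 to 30 (the C1–O bond of the epoxide, C10–O kept).** A trans-epoxide cannot come from the cis olefin of a six-membered ring, so it is made by invertive closure of a cis-1α,10α-diol through mesylate 31. The gain is that C1 and C10 become a cis-diol that can be set on a cyclohexene. The demand is that O1 is the only free secondary hydroxyl at that point and that no acid follows.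

**30 to 27 (O1–Si, the C3–O acyl bond, the C3–H bond).** Through 29 and 28 the benzoate goes back to the allylic alcohol and this to the Z-enone. The gain is that C3 is trigonal, as the key step leaves it. The demand is a reagent-controlled 1,2-reduction that gives 3β-OH while O1 stays silylated.

**27 to 21 and 25 (acyl–O8 bond).** The side chain is attached as a preformed acid because epoxidation of a tiglate on the ring could be neither face- nor chemoselective. 25 goes back through 24 and 23 to 22 (the C–O bonds of the oxirane and the carboxyl oxidation level). The demand is acylation of a hindered secondary alcohol next to a free tertiary one.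

**21 to 20 (C8–H).** The 8β-carbinol is taken back to the ketone. The gain is the second trigonal centre of the key step. The demand is hydride delivery to one face of a flexible ring, answered by leaving O10 free so that it carries the hydride to C8 (1,3-anti).

**20 to 19 (C3–C8, the key cut read backwards as a bond formation).** The ten-membered dione becomes a cis-fused decalin-3,8-diol. The gain is that the medium ring is replaced by two six-membered rings and C4=C5 is fixed as Z. Two design choices are made in 19:
- The ring-fusion hydroxyls are both β (cis to the C7 side chain). This is the cis-diol that the natural facial preferences of a carvone enolate and of a Felkin–Anh carbonyl addition deliver. For the 3α,8α-isomer the allyl nucleophile would have to enter C3 past an axial C9 or C11 substituent. The trans-diol would force a trans-decalin that cannot hold the diequatorial trans-lactone.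
- O1 is silylated and O10 is left free. This leaves the ring-fusion glycol as the only 1,2-diol and keeps O10 available for the directed reduction.

**19 to 14 (O1–Si, O8–Si, and the C1–O and C10–O bonds).** Through 18 and 17 the protecting groups are exchanged and the cis-1α,10α-diol is traced to the ring B olefin. Because the ring-fusion oxygens are β, the α-diol lies on the concave face. The demand is therefore cis-hydroxylation on the more hindered face, which the Woodward procedure provides and osmium tetroxide would not.

**14 to 10 (acyl C12–O6 bond, C12 oxidation level, C12–O bond).** Through 12 the lactone goes back to the isopropenyl group and the 6α-hydroxyl. The gain is that the carvone side chain is used unchanged. The demand is selective hydroboration of the 1,1-disubstituted olefin and primary-selective oxidation.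

**10 to 9 (C1=C10).** Ring B is opened at its olefin to an allyl group on C3 and a methallyl group on C8. The demand is that these are cis, which is the same condition as the cis-diol.

**9 to 7 and 8 (C2–C3).** The allyl group is removed from the carbonyl carbon. The demand is attack anti to the axial 8β-silyloxy group.

**7 to 5 (C6–O).** The 6α-hydroxyl is removed from the γ-position of the enone. The demand is that C8 is quaternary so that base can only form the linear dienolate.

**5 to 3 and 4 (C8–C9), then 3 to 1 (C8–O).** Oxygen is put on C8 before carbon, so that the second electrophile (carbon) enters anti to the isopropenyl group and leaves oxygen cis to it. All ring carbons then come from 1, 4 and 8.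

## Other disconnections considered

**Alternative 1:** The cut is O6–C12 and C11–C12: the lactone carbonyl is removed as carbon monoxide. The forward key step is a cyclocarbonylation (PdCl2, SnCl2, PPh3, CO; divalent palladium) of a substrate that already contains the ten-membered ring with a free 6-hydroxyl and a 7-ethynyl group. Hydrometalation of the alkyne, CO insertion and capture of the acyl metal by O6 give A1.
- In its favour: the α-methylene lactone appears in one step at the right oxidation level, with no C11 stereocentre, no selenium and no strong base late in the route. O3 and O8 arrive already differentiated (silyl and p-methoxybenzyl). On the end game it is the equal of the chosen plan, and better in the lactone construction.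
- Against it here: it does not address the ten-membered ring. The ring, the 1(10)E olefin and four stereocentres must come from an earlier macrocyclisation that is the hardest part of the problem. The 1(10),4-diene is a 1,5-diene prone to Cope rearrangement and to acid-induced transannular cyclisation under the Lewis-acidic tin conditions. The epoxide must then be introduced by peracid, with its face decided only by ring conformation and not by a stereospecific displacement.
- Comparison: in structure the chosen plan makes ring and Z olefin from six-membered rings and never has a 1(10) olefin in the medium ring. In mechanism A1 relies on a catalytic acyl-metal cascade, the chosen plan on a stoichiometric two-electron fragmentation. In step economy A1 is shorter after the ring exists but longer overall once the ring synthesis is counted.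

**Alternative 2:** The cut is a [3,3] shift that forms C8–C9 and breaks the C1–C6 bond of a carvone-derived 1,2-dialkenylcyclohexenol, followed by C7–C11. The forward key step is an anionic oxy-Cope rearrangement (KH, 18-crown-6) whose ten-membered enolate is alkylated at C7 by tert-butyl bromoacetate to give A2.
- In its favour: like the chosen plan it is a four-carbon ring expansion from carvone, but it forms a C–C bond and sets 1(10)E through the chair transition state and 4Z from the cyclohexene, and it adds the lactone carbons in the same flask. Up to the ten-membered ring it is better than the chosen plan in step economy.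
- Against it here: O8 is carried as a benzyldimethylsilyl group, so a Tamao–Fleming oxidation is needed beside two trisubstituted olefins. The C6 ketone must be reduced to the 6α-alcohol on a flexible ring. The acetate arm lacks C13, so an α-methylenation is still required. The face of the C7 alkylation and of the late 1,10-epoxidation rests on macrocyclic conformation. The 1,5-diene can revert by Cope rearrangement.
- Comparison: equal in its use of the chiral pool and of a ring expansion. Better in the number of steps to the ring. Weaker where the chosen plan is strongest, namely C1/C10 set stereospecifically on a decalin and C8 set by a directed reduction.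

**Alternative 3:** The cut is C9–C10. The forward key step is a reductive macrocyclisation with Ni(cod)2 (zerovalent nickel), PBu3 and Et3B that joins C10 of a methyl alkyne to C9 of a terminal epoxide. Syn addition across the alkyne gives the E olefin, and the epoxide stereocentre becomes the free 8β-hydroxyl of A3.
- In its favour: C8 comes from an enantiopure epoxide, which is as good as or better than the directed reduction used here. The 8-hydroxyl emerges as the only free alcohol, ready for esterification. O3, O6 and O12 are already differentiated, and the 2-substituted allyl ether leads to the α-methylene lactone without selenium. On these points it is the better plan.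
- Against it here: a ten-membered carbocycle must be closed by an intramolecular catalytic C–C coupling against medium-ring strain, at high dilution, with exo/endo regiochemistry of alkyne insertion to control. The open-chain substrate with the Z olefin and the C3, C6, C7 stereocentres needs a long linear sequence. The 1(10) olefin must again be epoxidised late under conformational control, and the product is a Cope-prone 1,5-diene.
- Comparison: in mechanism the ring is closed by bond formation there and released by bond cleavage here. In structure the chosen plan keeps every stereocentre-forming event on six-membered rings or under reagent or hydroxyl direction. In step economy A3 has the shorter end game and the chosen plan the shorter and safer access to the ring.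

Key step: step 11

Remark 1: germacrane numbering is kept for every intermediate; "3,8-cyclogermacrane" means the decalin with the extra C3–C8 bond; α is the face that carries O6, β the face that carries the C7–C11 bond.

Remark 2: C11 is formed without reliable control in step 6 and erased in step 20; compounds 12–32 are drawn as the 11S (α-methyl) epimer and the 11R epimer follows the same route.

Remark 3: isomers that converge (the C8 epimer of 3, the 10-O-acetyl isomer of 16, a silyl group moved from O8 to O3 in 9–17) are not drawn separately.

## Route

Step 1
Reactants: 1 (S)-carvone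
Product: 3 8α-(tert-butyldimethylsilyloxy)carvone, via silyl dienol ether 2 (not isolated)
Conditions: LiN(iPr)2, THF, −78 °C; TBSCl, DMPU, −78 → 0 °C; then mCPBA, NaHCO3, hexane–CH2Cl2, −20 °C → rt
Reagents that add atoms: tert-butyldimethylsilyl chloride CC(C)(C)[Si](C)(C)Cl; 3-chloroperoxybenzoic acid OOC(=O)c1cccc(Cl)c1
Why: Kinetic deprotonation at C8 (α′) and O-silylation give the cross-conjugated dienol ether; Rubottom oxidation epoxidises its electron-rich C3=C8 bond much faster than the isopropenyl group and the silyl group moves to the new oxygen (1,4-silyl shift). The C8 configuration (mainly trans to the isopropenyl group) does not matter because C8 is enolised again in step 2.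

Step 2
Reactants: 3 8α-(tert-butyldimethylsilyloxy)carvone, 4 3-bromo-2-methylprop-1-ene
Product: 5 8α-methallyl-8β-silyloxy enone
Conditions: LiN(iPr)2, THF–DMPU, −78 °C; then 4, −78 → −30 °C
Reagents that add atoms: none
Why: Enolate alkylation: allylic 1,2-strain with the C8 silyloxy group holds the C7 isopropenyl group pseudoaxial in the tetrasubstituted lithium enolate, so the bromide should enter C8 from the opposite (α) face and leave the silyloxy group β, cis to the side chain.

Step 3
Reactants: 5 8α-methallyl-8β-silyloxy enone
Product: 7 6α-hydroxy enone, via linear silyl dienol ether 6 (not isolated)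
Conditions: LiN(iPr)2, THF, −78 °C; TMSCl, −78 → 0 °C; then mCPBA, NaHCO3, CH2Cl2, −40 °C; aq. NaHCO3/Na2S2O3
Reagents that add atoms: 3-chloroperoxybenzoic acid OOC(=O)c1cccc(Cl)c1
Why: With C8 quaternary the base can only remove a γ-proton (C6), and silylation gives the linear dienol ether; vinylogous Rubottom oxidation attacks its terminal C5=C6 bond (the position electrophiles take in 3-silyloxy-3,5-dienes) anti to the C7 isopropenyl group, and collapse restores the enone with the new 6α-hydroxyl trans to the side chain. The dienol ether should react far faster with the peracid than the two 1,1-disubstituted olefins.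

Step 4
Reactants: 7 6α-hydroxy enone, 8 allylmagnesium bromide
Product: 9 3α-allyl-3β,6α-diol 8-silyl ether
Conditions: 8 (3 equiv), THF, −78 → −40 °C; aq. NH4Cl
Reagents that add atoms: none
Why: Grignard 1,2-addition: in the half-chair with O6, the isopropenyl group and the methallyl group equatorial, the bulky 8β-silyloxy group is axial and the reagent should attack C3 anti to it (Felkin–Anh, axial attack on the α face). The new hydroxyl is then β and cis to O8, and the allyl group is cis to the methallyl group; the first equivalent is consumed by the C6 hydroxyl.

Step 5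
Reactants: 9 3α-allyl-3β,6α-diol 8-silyl ether
Product: 10 cis-fused 3,8-cyclogermacra-1(10),4,11(13)-triene
Conditions: second-generation Grubbs catalyst RuCl2(=CHPh)(PCy3)(H2IMes) (5 mol %), CH2Cl2, 40 °C
Reagents that add atoms: none
Why: Ring-closing olefin metathesis between the monosubstituted allyl olefin and the 1,1-disubstituted methallyl olefin on adjacent cis positions closes ring B as a trisubstituted cyclohexene with loss of ethene. The isopropenyl group sits on the other face and could only give a slower tetrasubstituted olefin.

Step 6
Reactants: 10 cis-fused 3,8-cyclogermacra-1(10),4,11(13)-triene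
Product: 12 12-hydroxy compound (3β,6α,12-triol 8-silyl ether), via B-alkyl-9-BBN adduct 11 (not isolated)
Conditions: 9-BBN (4 equiv), THF, 0 °C → rt; then NaOH, H2O2, 0 °C → rt
Reagents that add atoms: hydrogen peroxide OO
Why: Hydroboration–oxidation: 9-BBN adds anti-Markovnikov to the 1,1-disubstituted isopropenyl group and should leave the two trisubstituted ring olefins; alkaline peroxide gives the primary C12 alcohol. C11 is formed without reliable control and is removed later.

Step 7
Reactants: 12 12-hydroxy compound (3β,6α,12-triol 8-silyl ether)
Product: 14 trans-12,6α-lactone, via lactol 13 (not isolated)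
Conditions: TEMPO (0.2 equiv), PhI(OAc)2 (2.5 equiv), CH2Cl2, rt
Reagents that add atoms: none
Why: Oxidative lactonisation of a 1,4-diol: the oxoammonium oxidant takes the primary alcohol to the aldehyde, which closes with the 6α-hydroxyl to the lactol and is oxidised on to the lactone. O6 (α) and C11 (β) are both equatorial on ring A, so the γ-lactone is trans-fused.

Step 8
Reactants: 14 trans-12,6α-lactone
Product: 17 1α,10α-diol (1α,3β,10α-triol 8-silyl ether), via iodo acetate 15 (not isolated), via hydroxy acetate 16 (not isolated)
Conditions: I2, AgOAc, AcOH, rt; H2O (2 equiv), 45 °C; then K2CO3, MeOH, 0 °C; aq. citric acid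
Reagents that add atoms: silver acetate CC(=O)[O-].[Ag+]
Why: Woodward cis-hydroxylation: iodine adds to C1=C10 on the convex β face (the face of the ring-fusion oxygens), acetate opens the iodonium ion at tertiary C10 from the α face (trans-diaxial, Markovnikov), the acetate carbonyl then displaces the C1 iodide on the same α face with silver assistance, and water opens the acetoxonium ion to the cis-hydroxy acetate. Both oxygens therefore end on the concave α face, which osmium tetroxide would not reach; methanolysis removes the acetyl group while O8 is still silylated. The ring A olefin is deactivated by its allylic acyloxy group and shielded by quaternary C3.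

Step 9
Reactants: 17 1α,10α-diol (1α,3β,10α-triol 8-silyl ether)
Product: 18 1α,3β,8β,10α-tetraol lactone
Conditions: HF·pyridine, pyridine, THF, 0 → 40 °C
Reagents that add atoms: none
Why: Fluoride cleavage of the tertiary silyl ether under buffered, non-basic conditions; basic fluoride is avoided because a free 8β-alkoxide, cis to C11, could attack the lactone carbonyl.

Step 10
Reactants: 18 1α,3β,8β,10α-tetraol lactone
Product: 19 1α-triethylsilyl ether (decalin-3β,8β-diol, key-step precursor)
Conditions: Et3SiCl, imidazole, DMF, 0 °C
Reagents that add atoms: triethylsilyl chloride CC[Si](Cl)(CC)CC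
Why: Silylation with a silyl chloride and imidazole should touch only the single secondary hydroxyl (O1), since O3, O8 and O10 are tertiary. This leaves the ring-fusion glycol as the only free 1,2-diol and keeps O10 free to direct step 12.

Step 11
Reactants: 19 1α-triethylsilyl ether (decalin-3β,8β-diol, key-step precursor)
Product: 20 ten-membered 3,8-dione lactone
Conditions: Pb(OAc)4 (1.1 equiv), K2CO3, CH2Cl2, −20 → 0 °C, 15 min
Reagents that add atoms: none
Why: Criegee glycol cleavage: the cis ring-fusion diol exchanges two acetates on tetravalent lead to give a five-membered cyclic plumbate, and a two-electron fragmentation breaks C3–C8 while lead leaves as divalent lead diacetate, so both carbons become ketones. The closest known reaction is the lead tetraacetate cleavage of cis-decalin-9,10-diols to cyclodecane-1,6-diones. No ring is closed by bond formation: the ten-membered ring is set free by cutting the bond shared by the two six-membered rings, so there is no mode of closure to control. No stereocentre is formed; C3 and C8 become trigonal (the 3β,8β-diol used here and its 3α,8α-isomer would give the same dione), and the 4Z geometry is that of the ring A cyclohexene. The selectivity needed is chemoselectivity: O1 is silylated, so the only free vicinal diol is the ditertiary C3/C8 pair, and the isolated tertiary O10 is not attacked at 0 °C. Solid K2CO3 takes up the acetic acid, and low temperature and short contact protect the product, whose 1,6-dione can undergo transannular aldol reaction and whose C8 ketone has O6 and O10 in β-positions.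

Step 12
Reactants: 20 ten-membered 3,8-dione lactone
Product: 21 8β,10α-diol enone
Conditions: Me4NBH(OAc)3 (5 equiv), MeCN–AcOH (1:1), −30 °C
Reagents that add atoms: none
Why: Evans–Saksena reduction: the free tertiary 10α-hydroxyl exchanges an acetate on boron and delivers hydride to the β-ketone C8 through a chair-like six-membered transition state, which should give the 1,3-anti diol, here the 8β-alcohol. The C3 enone has no β-hydroxyl (O1 is silylated) and the reagent does not reduce ketones that lack one.

Step 13
Reactants: 22 (E)-2-methylbut-2-en-1-ol
Product: 23 (2S,3S)-epoxy alcohol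
Conditions: Ti(OiPr)4 (10 mol %), L-(+)-diethyl tartrate (12 mol %), t-BuOOH, 4 Å MS, CH2Cl2, −20 °C
Reagents that add atoms: tert-butyl hydroperoxide CC(C)(C)OO
Why: Sharpless asymmetric epoxidation of a trisubstituted E-allylic alcohol; with L-(+)-tartrate the oxygen is delivered to the face that gives the (2S,3S)-epoxy alcohol, and the two methyl groups stay cis.

Step 14
Reactants: 23 (2S,3S)-epoxy alcohol
Product: 25 (2R,3S)-epoxy acid, via epoxy aldehyde 24 (not isolated)
Conditions: TEMPO (0.2 equiv), PhI(OAc)2 (2.2 equiv), MeCN–H2O (1:1), rt
Reagents that add atoms: water O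
Why: Oxoammonium oxidation in aqueous acetonitrile takes the primary alcohol through the aldehyde and its hydrate to the acid without touching the epoxide. The C2 descriptor changes to R only because the carboxyl group outranks C3.

Step 15
Reactants: 21 8β,10α-diol enone, 25 (2R,3S)-epoxy acid
Product: 27 8β-glycidic ester, via mixed anhydride 26 (not isolated)
Conditions: 25, 2,4,6-trichlorobenzoyl chloride, Et3N, THF, rt; then 21, DMAP, toluene, rt
Reagents that add atoms: none
Why: Yamaguchi esterification: DMAP attacks the mixed anhydride at the glycidic carbonyl and the acylpyridinium acylates the hindered secondary 8β-hydroxyl. The tertiary O10 does not react and the acid has no α-hydrogen to epimerise.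

Step 16
Reactants: 27 8β-glycidic ester
Product: 28 3β-allylic alcohol
Conditions: (R)-2-methyl-CBS-oxazaborolidine (1.2 equiv), catecholborane (3 equiv), toluene, −78 °C
Reagents that add atoms: none
Why: Corey–Bakshi–Shibata reduction: the (R)-oxazaborolidine should bind the enone carbonyl with the larger α-methylalkenyl side (C4) away from boron and deliver hydride 1,2 to give the 3S (3β) alcohol under reagent control. Esters, lactone and the side-chain epoxide are not reduced by catecholborane at this temperature.

Step 17
Reactants: 28 3β-allylic alcohol
Product: 29 3β-benzoate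
Conditions: BzCl, pyridine, DMAP (cat.), CH2Cl2, 0 °C → rt
Reagents that add atoms: benzoyl chloride O=C(Cl)c1ccccc1
Why: Acylation of the only secondary hydroxyl (allylic O3) under nucleophilic catalysis; the tertiary O10 is inert.

Step 18
Reactants: 29 3β-benzoate
Product: 30 1α,10α-diol diester
Conditions: HF·pyridine, pyridine, THF, 0 °C
Reagents that add atoms: none
Why: Buffered fluoride removes the secondary triethylsilyl ether; this is done before the acid-sensitive 1,10-epoxide exists, and the glycidic ester, deactivated by its carbonyl group, should not be opened.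

Step 19
Reactants: 30 1α,10α-diol diester
Product: 32 11,13-dihydro target (1β,10α-epoxide), via 1α-mesylate 31 (not isolated)
Conditions: MsCl, Et3N, CH2Cl2, −20 °C; then NaH, THF, 0 °C
Reagents that add atoms: none
Why: Sulfonylation of the only secondary hydroxyl (O1), then intramolecular Williamson closure: the C10 alkoxide attacks C1 on the β face with inversion (3-exo-tet), so the cis-1α,10α-diol becomes the trans (1β,10α) epoxide that a ring E olefin would give.

Step 20
Reactants: 32 11,13-dihydro target (1β,10α-epoxide)
Product: 34 CNP0324463.5, via 11-phenylselanyl lactone 33 (not isolated)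
Conditions: KN(SiMe3)2, THF, −78 °C; PhSeBr, −78 °C; then H2O2 (30 %), pyridine, CH2Cl2, 0 °C → rt
Reagents that add atoms: none
Why: Selenoxide route to the α-methylene lactone: the lactone α-hydrogen is the only carbon acid, its potassium enolate is selenenylated at C11 on the face away from H7, and the selenoxide formed with H2O2 undergoes syn-elimination, which can then use only a C13 hydrogen and should give the exocyclic olefin. Both C11 epimers converge.

## Compound list

1 | (S)-carvone, (5S)-2-methyl-5-(prop-1-en-2-yl)cyclohex-2-en-1-one | CC1=CC[C@@H](CC1=O)C(C)=C | starting material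
2 | cross-conjugated TBS dienol ether of carvone, (S)-1-(tert-butyldimethylsilyloxy)-6-methyl-3-(prop-1-en-2-yl)cyclohexa-1,5-diene | CC1=CC[C@@H](C=C1O[Si](C)(C)C(C)(C)C)C(C)=C | intermediate
3 | (5R,6R)-6-(tert-butyldimethylsilyloxy)-2-methyl-5-(prop-1-en-2-yl)cyclohex-2-en-1-one (8α-OTBS, trans to the isopropenyl group) | CC1=CC[C@@H]([C@@H](O[Si](C)(C)C(C)(C)C)C1=O)C(C)=C | intermediate
4 | 3-bromo-2-methylprop-1-ene | C=C(C)CBr | starting material
5 | (5R,6S)-6-(tert-butyldimethylsilyloxy)-2-methyl-6-(2-methylprop-2-en-1-yl)-5-(prop-1-en-2-yl)cyclohex-2-en-1-one (8α-methallyl, 8β-OTBS) | CC1=CC[C@@H]([C@](CC(C)=C)(O[Si](C)(C)C(C)(C)C)C1=O)C(C)=C | intermediate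
6 | linear TMS dienol ether of 5 (C3-OTMS, C3=C4 and C5=C6 olefins) | CC1=C(O[Si](C)(C)C)[C@@](CC(C)=C)(O[Si](C)(C)C(C)(C)C)[C@@H](C(C)=C)C=C1 | intermediate
7 | (4R,5S,6S)-6-(tert-butyldimethylsilyloxy)-4-hydroxy-2-methyl-6-(2-methylprop-2-en-1-yl)-5-(prop-1-en-2-yl)cyclohex-2-en-1-one (6α-OH) | CC1=C[C@@H](O)[C@@H]([C@](CC(C)=C)(O[Si](C)(C)C(C)(C)C)C1=O)C(C)=C | intermediate
8 | allylmagnesium bromide | C=CC[Mg]Br | starting material
9 | 3α-allyl-8α-methallyl-7β-isopropenyl-4-methylcyclohex-4-ene-3β,6α,8β-triol 8-O-TBS ether | C=CC[C@@]1(O)C(C)=C[C@@H](O)[C@H](C(C)=C)[C@]1(CC(C)=C)O[Si](C)(C)C(C)(C)C | intermediate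
10 | cis-fused 3,8-cyclogermacra-1(10),4,11(13)-triene-3β,6α,8β-triol 8-O-TBS ether | C=C(C)[C@H]1[C@H](O)C=C(C)[C@]2(O)CC=C(C)C[C@]12O[Si](C)(C)C(C)(C)C | intermediate
11 | 12-(9-borabicyclo[3.3.1]nonan-9-yl) adduct of 10 (11R) | C[C@H](CB1C2CCCC1CCC2)[C@H]1[C@H](O)C=C(C)[C@]2(O)CC=C(C)C[C@]12O[Si](C)(C)C(C)(C)C | intermediate
12 | (11S)-3,8-cyclogermacra-1(10),4-diene-3β,6α,8β,12-tetraol 8-O-TBS ether | C[C@H](CO)[C@H]1[C@H](O)C=C(C)[C@]2(O)CC=C(C)C[C@]12O[Si](C)(C)C(C)(C)C | intermediate
13 | lactol of 14 (12-hydroxy-12,6α-epoxy compound, C12 unassigned) | C[C@@H]1C(O)O[C@@H]2C=C(C)[C@]3(O)CC=C(C)C[C@]3(O[Si](C)(C)C(C)(C)C)[C@@H]12 | intermediate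
14 | (11S)-3β-hydroxy-8β-(tert-butyldimethylsilyloxy)-3,8-cyclogermacra-1(10),4-dien-12,6α-olide (trans-lactone) | C[C@@H]1C(=O)O[C@@H]2C=C(C)[C@]3(O)CC=C(C)C[C@]3(O[Si](C)(C)C(C)(C)C)[C@@H]12 | intermediate
15 | 10α-acetoxy-1β-iodo derivative of 14 (trans-iodo acetate) | C[C@@H]1C(=O)O[C@@H]2C=C(C)[C@]3(O)C[C@@H](I)[C@](C)(OC(C)=O)C[C@]3(O[Si](C)(C)C(C)(C)C)[C@@H]12 | intermediate
16 | 1α-acetoxy-10α-hydroxy derivative of 14 (cis-hydroxy acetate) | C[C@@H]1C(=O)O[C@@H]2C=C(C)[C@]3(O)C[C@H](OC(C)=O)[C@](C)(O)C[C@]3(O[Si](C)(C)C(C)(C)C)[C@@H]12 | intermediate
17 | (11S)-1α,3β,10α-trihydroxy-8β-(tert-butyldimethylsilyloxy)-3,8-cyclogermacr-4-en-12,6α-olide | C[C@@H]1C(=O)O[C@@H]2C=C(C)[C@]3(O)C[C@H](O)[C@](C)(O)C[C@]3(O[Si](C)(C)C(C)(C)C)[C@@H]12 | intermediate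
18 | (11S)-1α,3β,8β,10α-tetrahydroxy-3,8-cyclogermacr-4-en-12,6α-olide | C[C@@H]1C(=O)O[C@@H]2C=C(C)[C@]3(O)C[C@H](O)[C@](C)(O)C[C@]3(O)[C@@H]12 | intermediate
19 | (11S)-3β,8β,10α-trihydroxy-1α-(triethylsilyloxy)-3,8-cyclogermacr-4-en-12,6α-olide (cis-fused decalin-3,8-diol, key-step precursor) | C[C@@H]1C(=O)O[C@@H]2C=C(C)[C@]3(O)C[C@H](O[Si](CC)(CC)CC)[C@](C)(O)C[C@]3(O)[C@@H]12 | intermediate
20 | (4Z,11S)-10α-hydroxy-3,8-dioxo-1α-(triethylsilyloxy)germacr-4-en-12,6α-olide (key-step product) | C[C@@H]1C(=O)O[C@@H]2/C=C(/C)C(=O)C[C@H](O[Si](CC)(CC)CC)[C@](C)(O)CC(=O)[C@@H]12 | intermediate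
21 | (4Z,11S)-8β,10α-dihydroxy-3-oxo-1α-(triethylsilyloxy)germacr-4-en-12,6α-olide | C[C@@H]1C(=O)O[C@@H]2/C=C(/C)C(=O)C[C@H](O[Si](CC)(CC)CC)[C@](C)(O)C[C@@H](O)[C@@H]12 | intermediate
22 | (E)-2-methylbut-2-en-1-ol | C/C=C(\C)CO | starting material
23 | [(2S,3S)-2,3-dimethyloxiran-2-yl]methanol | OC[C@]1(C)O[C@H]1C | intermediate
24 | (2R,3S)-2,3-dimethyloxirane-2-carbaldehyde | O=C[C@]1(C)O[C@H]1C | intermediate
25 | (2R,3S)-2,3-dimethyloxirane-2-carboxylic acid | OC(=O)[C@]1(C)O[C@H]1C | intermediate
26 | mixed anhydride of 25 with 2,4,6-trichlorobenzoic acid | O=C(OC(=O)c1c(Cl)cc(Cl)cc1Cl)[C@]1(C)O[C@H]1C | intermediate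
27 | (4Z,11S)-8β-[(2R,3S)-2,3-dimethyloxirane-2-carbonyloxy]-10α-hydroxy-3-oxo-1α-(triethylsilyloxy)germacr-4-en-12,6α-olide | C[C@@H]1C(=O)O[C@@H]2/C=C(/C)C(=O)C[C@H](O[Si](CC)(CC)CC)[C@](C)(O)C[C@@H](OC(=O)[C@]3(C)O[C@H]3C)[C@@H]12 | intermediate
28 | 3β-hydroxy (3S) analogue of 27 (3β,10α-diol) | C[C@@H]1C(=O)O[C@@H]2/C=C(/C)[C@@H](O)C[C@H](O[Si](CC)(CC)CC)[C@](C)(O)C[C@@H](OC(=O)[C@]3(C)O[C@H]3C)[C@@H]12 | intermediate
29 | 3β-benzoyloxy-8β-[(2R,3S)-2,3-dimethyloxirane-2-carbonyloxy]-10α-hydroxy-1α-(triethylsilyloxy)germacr-4Z-en-12,6α-olide (11S) | C[C@@H]1C(=O)O[C@@H]2/C=C(/C)[C@@H](OC(=O)c3ccccc3)C[C@H](O[Si](CC)(CC)CC)[C@](C)(O)C[C@@H](OC(=O)[C@]3(C)O[C@H]3C)[C@@H]12 | intermediate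
30 | 3β-benzoyloxy-8β-[(2R,3S)-2,3-dimethyloxirane-2-carbonyloxy]-1α,10α-dihydroxygermacr-4Z-en-12,6α-olide (11S) | C[C@@H]1C(=O)O[C@@H]2/C=C(/C)[C@@H](OC(=O)c3ccccc3)C[C@H](O)[C@](C)(O)C[C@@H](OC(=O)[C@]3(C)O[C@H]3C)[C@@H]12 | intermediate
31 | 1α-methanesulfonate of 30 | C[C@@H]1C(=O)O[C@@H]2/C=C(/C)[C@@H](OC(=O)c3ccccc3)C[C@H](OS(C)(=O)=O)[C@](C)(O)C[C@@H](OC(=O)[C@]3(C)O[C@H]3C)[C@@H]12 | intermediate
32 | (11S)-3β-benzoyloxy-8β-[(2R,3S)-2,3-dimethyloxirane-2-carbonyloxy]-1β,10α-epoxygermacr-4Z-en-12,6α-olide (11,13-dihydro target) | C[C@@H]1C(=O)O[C@@H]2/C=C(/C)[C@@H](OC(=O)c3ccccc3)C[C@H]3O[C@]3(C)C[C@@H](OC(=O)[C@]3(C)O[C@H]3C)[C@@H]12 | intermediate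
33 | 11β-phenylselanyl derivative of 32 (11α-methyl) | C[C@]1([Se]c3ccccc3)C(=O)O[C@@H]2/C=C(/C)[C@@H](OC(=O)c3ccccc3)C[C@H]3O[C@]3(C)C[C@@H](OC(=O)[C@]3(C)O[C@H]3C)[C@@H]12 | intermediate
34 | CNP0324463.5, 3β-benzoyloxy-8β-[(2R,3S)-2,3-dimethyloxirane-2-carbonyloxy]-1β,10α-epoxygermacra-4Z,11(13)-dien-12,6α-olide | C=C1C(=O)O[C@@H]2/C=C(/C)[C@@H](OC(=O)c3ccccc3)C[C@H]3O[C@]3(C)C[C@@H](OC(=O)[C@]3(C)O[C@H]3C)[C@@H]12 | target

## Step count and least certain steps

Total step count: 20. Longest linear sequence: 18 steps (steps 1–12 and 15–20; steps 13 and 14 make acid 25).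

**Step 11 (key step).** The fragmentation itself should be fast. The likely failure is decay of the product afterwards, because the acetic acid released can promote transannular aldol reaction of the 1,6-dione (C2 or C9 enol onto the opposite carbonyl) or β-elimination of O6 through the C7 enol of the new C8 ketone, which would also scramble C7. Fallback: the dione is not isolated. The scission is run from 19 in MeCN–AcOH at −30 °C and Me4NBH(OAc)3 is added to the same flask, so that the C8 ketone is reduced under hydroxyl direction as it forms; the route is rejoined at 21. No new compound is needed.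

**Step 2.** The base may remove a γ-proton (C6) in competition with the less acidic, oxygen-bearing C8 proton, so that alkylation occurs at C4 through the linear dienolate. Fallback from 3: soft enolisation (TMSOTf, Et3N, CH2Cl2, 0 °C) toward the oxygenated carbon gives the bis(silyl) enediol ether F1. Methyllithium (THF, 0 °C) cleaves its O–SiMe3 bond and releases the C3 lithium enolate regiospecifically, and 4 then alkylates C8 to give 5.

**Step 3.** The peracid may attack C4 (α) of the dienol ether or one of the 1,1-disubstituted olefins, so regio- or chemoselectivity would be lost. Fallback from 6 (made as in step 3): singlet oxygen (O2, tetraphenylporphyrin, hν, CH2Cl2, −78 °C) adds across C3 and C6 of the silyloxy diene in a [4+2] reaction, which fixes oxygen at C6 and spares olefins that can only react by the slow ene path. Methanol work-up gives the 6α-hydroperoxy enone F2, and PPh3 reduces it to 7.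

**Step 8.** The iodonium ion may be captured by the C3 hydroxyl across ring B (iodoetherification), or the tertiary allylic C3 hydroxyl may ionise in warm acetic acid, instead of anti-opening by acetate on the concave face. Fallback from 14, without iodine(I) chemistry:
- mCPBA (NaHCO3, CH2Cl2, 0 °C) should epoxidise the more electron-rich ring B olefin on the convex face to give the 1β,10β-epoxide F3.
- Dilute HClO4 in THF–H2O at 0 °C opens it with water at tertiary C10 (inversion) to the 1β,10α-diol F4.
- Dess–Martin oxidation of the secondary hydroxyl gives the 10α-hydroxy-1-ketone F5.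
- NaBH4 (MeOH, −40 °C) attacks from the convex β face, anti to O10, and gives the 1α,10α-diol 17.

**Step 12.** The medium ring may not adopt the chair-like delivery geometry, or O10 may be tied up as a hemiketal with C3, so that hydride reaches the other face. Fallback from 20: NaBH4 in MeOH–CH2Cl2 at −78 °C reduces the saturated ketone chemoselectively. If the 8α-alcohol F6 results, Mitsunobu esterification with 25 (PPh3, diisopropyl azodicarboxylate, toluene, 0 °C) inverts C8 and gives 27 directly.

**Step 16.** The twisted Z-enone of the ten-membered ring may not present C4 as the large group, so that reagent and ring conformation are mismatched and facial selectivity is poor. Fallback from 27: reduction in the opposite, then matched, sense with the (S)-oxazaborolidine gives the 3α-alcohol F7. Mitsunobu reaction with benzoic acid (PPh3, diisopropyl azodicarboxylate) inverts C3 and gives the 3β-benzoate 29.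

## Further compounds

F0 | step 11 | none | none
F1 | step 2 | bis(silyl) enediol ether of 3 (C3-OTMS, C8-OTBS, C3=C8 olefin) | CC1=CC[C@H](C(C)=C)C(O[Si](C)(C)C(C)(C)C)=C1O[Si](C)(C)C
F2 | step 3 | 6α-hydroperoxy analogue of 7 | CC1=C[C@@H](OO)[C@@H]([C@](CC(C)=C)(O[Si](C)(C)C(C)(C)C)C1=O)C(C)=C
F3 | step 8 | 1β,10β-epoxide of 14 | C[C@@H]1C(=O)O[C@@H]2C=C(C)[C@]3(O)C[C@H]4O[C@@]4(C)C[C@]3(O[Si](C)(C)C(C)(C)C)[C@@H]12
F4 | step 8 | 1β,10α-diol (trans) from F3 | C[C@@H]1C(=O)O[C@@H]2C=C(C)[C@]3(O)C[C@@H](O)[C@](C)(O)C[C@]3(O[Si](C)(C)C(C)(C)C)[C@@H]12
F5 | step 8 | 10α-hydroxy-1-ketone from F4 | C[C@@H]1C(=O)O[C@@H]2C=C(C)[C@]3(O)CC(=O)[C@](C)(O)C[C@]3(O[Si](C)(C)C(C)(C)C)[C@@H]12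
F6 | step 12 | 8α-hydroxy epimer of 21 | C[C@@H]1C(=O)O[C@@H]2/C=C(/C)C(=O)C[C@H](O[Si](CC)(CC)CC)[C@](C)(O)C[C@H](O)[C@@H]12
F7 | step 16 | 3α-hydroxy epimer of 28 | C[C@@H]1C(=O)O[C@@H]2/C=C(/C)[C@H](O)C[C@H](O[Si](CC)(CC)CC)[C@](C)(O)C[C@@H](OC(=O)[C@]3(C)O[C@H]3C)[C@@H]12
A1 | alternative 1 | 3-O-TBS, 8-O-PMB germacra-1(10)E,4Z,11(13)-trien-12,6-olide | C=C1C(=O)O[C@@H]2/C=C(/C)[C@@H](O[Si](C)(C)C(C)(C)C)C/C=C(\C)C[C@@H](OCc3ccc(OC)cc3)[C@@H]12
A2 | alternative 2 | 1(10)E,4Z-cyclodecadien-6-one with C7 tert-butyl acetate arm, C8 benzyldimethylsilyl group and 3-O-TBS | O=C1[C@H](CC(=O)OC(C)(C)C)[C@H]([Si](C)(C)Cc2ccccc2)C/C(C)=C/C[C@H](O[Si](C)(C)C(C)(C)C)/C(C)=C\1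
A3 | alternative 3 | 8β-hydroxy-1(10)E,4Z-cyclodecadiene with 3-O-PMB, 6-O-TBS and 12-O-TBS | O[C@@H]1C/C(C)=C/C[C@H](OCc2ccc(OC)cc2)/C(C)=C\[C@@H](O[Si](C)(C)C(C)(C)C)[C@@H]1C(=C)CO[Si](C)(C)C(C)(C)C
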